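## Retrosynthetic overview

- The target is (13E)-6β-acetoxy-7α-(3-methylbutanoyloxy)labda-8,13-dien-15-oic acid. The C7–O bond and the C8=C9 double bond are made last, by allylic transposition of a C9 tertiary carbinol steered by the 6β-acetate. The side chain C11–C16 is added to a C9 ketone and finished by alkyne carbometalation.
- Ring B (C5–C10) is read as 2,6-dimethyl-1,4-benzoquinone: C6 and C9 are its carbonyl carbons, C8 and C10 carry its methyl groups, and the C7 oxygen is relayed from C9.
- Key disconnection: ring A is cut at C1–C10 and C4–C5, a [4+2] cycloaddition of a C1–C4 diene across the quinone C5=C10 bond. It is possible because C10 is the β-carbon of the C6 enone and the gem-dimethyl carbon C4 meets the unsubstituted C5. A silyloxy group placed at C2 (removed in step 7) makes C1 the nucleophilic diene terminus.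
- Ring order: ring B is bought as the quinone, ring A is closed in the key step, and the trans ring fusion follows by C5 epimerisation. Stereocentres: C10 (catalyst), C5 (equilibration), C6 (hydride from the α face), C7 (transposition).

Key step: step 2

Remarks on the chemistry:

- Atoms are numbered as in the labdane skeleton of the target (ring A = C1–C5, C10; ring B = C5–C10; side chain C11–C16). β is the face of the C10 methyl group.
- Assumption: the (R)-configured oxazaborolidinium catalyst is taken to direct the diene to the α face of the bound quinone, by analogy with its sense of induction on acrylates bound through the same carbonyl/α-C–H contact. If the adduct proved antipodal, the (S)-catalyst would be used with nothing else changed.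
- Assumption: the C9 carbinol configuration drawn for the intermediates (OH β) is the expected one. It is of no consequence, because C9 becomes trigonal in step 11.

## Route

Step 1
Reactants: 1 mesityl oxide (4-methylpent-3-en-2-one)
Product: 3 4-methyl-2-(triisopropylsilyloxy)penta-1,3-diene, via lithium dienolate 2 (not isolated)
Conditions: LiN(iPr)2, THF, −78 °C; iPr3SiOSO2CF3, −78 → 0 °C
Reagents that add atoms: triisopropylsilyl trifluoromethanesulfonate, CC(C)[Si](OS(=O)(=O)C(F)(F)F)(C(C)C)C(C)C
Why: Kinetic deprotonation of the methyl ketone at its α′-methyl group should give the cross-conjugated dienolate, which is O-silylated (silyl enol ether formation); no stereocentre is formed.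

Step 2
Reactants: 3 4-methyl-2-(triisopropylsilyloxy)penta-1,3-diene (1.5 equiv); 4 2,6-dimethyl-1,4-benzoquinone
Product: 5 cis-fused cycloadduct, (4aR,8aS)-2,5,5,8a-tetramethyl-7-(triisopropylsilyloxy)-4a,5,8,8a-tetrahydronaphthalene-1,4-dione (labdane numbering: 6,9-dione, C2 silyl enol ether, C7=C8, 5β-H, 10β-CH3)
Conditions: (R)-3,3-diphenyl-1-(2-methylphenyl)tetrahydro-1H,3H-pyrrolo[1,2-c][1,3,2]oxazaborole protonated with HN(SO2CF3)2 (0.2 equiv), CH2Cl2, −78 → −40 °C
Reagents that add atoms: none
Why: The oxazaborolidinium cation should bind the C6 carbonyl oxygen of 4 (the more basic carbonyl, flanked by two C–H bonds, one of which contacts the catalyst oxygen), so that C10 becomes the β-carbon of the activated enone; the CH2 terminus C1 of diene 3, made its most nucleophilic carbon by the C2 silyloxy group, bonds to C10 first and the gem-dimethyl terminus C4 then closes onto C5, in a strongly asynchronous [4+2] cycloaddition that can also run stepwise through a silyloxyallyl cation and a boron enolate (Mukaiyama–Michael addition, then ring closure), so the low s-cis population of a Z-substituted diene should not stop it. The closest known reaction type is the oxazaborolidinium-catalysed enantioselective Diels–Alder reaction of 1,4-benzoquinones with 2-silyloxy-1,3-dienes. Ring A closes in the intermolecular (4+2) mode, both new bonds forming suprafacially on one face of the quinone C5=C10 bond. C10 (quaternary) and C5 therefore arise cis to each other, and the absolute configuration at C10 is controlled by the catalyst, whose aryl group should cover the β face of the bound enone so that the diene enters from the α face; C5 is corrected in step 3. The step needs regioselectivity (C1 to C10, C4 to C5), secured by the catalyst binding site together with the diene polarisation and reinforced sterically because the hindered C4 terminus meets the unsubstituted C5, and site selectivity, secured because the two ring C=C bonds of 4 are related by symmetry and the remaining C7=C8 bond of 5 is a less electrophilic, more hindered enedione.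

Step 3
Reactants: 5 cis-fused cycloadduct
Product: 6 trans-fused enedione, (4aS,8aS)-2,5,5,8a-tetramethyl-7-(triisopropylsilyloxy)-4a,5,8,8a-tetrahydronaphthalene-1,4-dione (5α-H, 10β-CH3)
Conditions: 1,8-diazabicyclo[5.4.0]undec-7-ene (0.2 equiv), toluene, 23 °C, argon
Reagents that add atoms: none
Why: Base-mediated epimerisation (enolisation and reprotonation at C5, α to the C6 ketone) should convert the cis adduct into the trans-fused enedione, expected to be the more stable isomer and reached by axial protonation of the C5–C6 enolate on the α face, anti to the C10 methyl group; C10 is quaternary and cannot change.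

Step 4
Reactants: 6 trans-fused enedione
Product: 7 6β-hydroxy-4,4,8,10β-tetramethyl-2-(triisopropylsilyloxy)-5α-decalin-2,7-dien-9-one
Conditions: NaBH4, CeCl3·7H2O, MeOH/CH2Cl2, −78 °C
Reagents that add atoms: none
Why: Luche 1,2-reduction should select the C6 carbonyl (the C9 carbonyl is shielded by the quaternary C10 and the C8 methyl group), and hydride should enter from the α face because the β face of C6 is blocked by the syn-axial C4 and C10 methyl groups, which sets the 6β-hydroxyl.

Step 5
Reactants: 7 6β-hydroxy enone; 8 4-bromo-1-(trimethylsilyl)but-1-yne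
Product: 10 6β,9β-dihydroxy-9α-[4-(trimethylsilyl)but-3-ynyl]-4,4,8,10β-tetramethyl-2-(triisopropylsilyloxy)-5α-decalin-2,7-diene, via Grignard reagent 9 (not isolated)
Conditions: 8, Mg, THF, 23 °C; then 7 (9 in 2.5 equiv), LaCl3·2LiCl (0.3 equiv), THF, 0 → 23 °C; aq. NH4Cl
Reagents that add atoms: none
Why: Lanthanum-promoted Grignard 1,2-addition to the hindered C9 enone carbonyl (one equivalent of 9 is spent on the C6 hydroxyl) should give the tertiary allylic alcohol; the nucleophile is expected to enter anti to the C10 methyl group (9β-carbinol), a stereocentre that is erased in step 11.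

Step 6
Reactants: 10 bis-silylated diol
Product: 11 9α-(but-3-ynyl)-6β,9β-dihydroxy-4,4,8,10β-tetramethyl-5α-decalin-7-en-2-one
Conditions: Bu4NF (3 equiv), wet THF, 0 → 23 °C
Reagents that add atoms: none
Why: Fluoride should cleave both the alkynyl C–Si bond and the silyl enol ether, whose enolate is protonated to the C2 ketone (desilylation); no stereocentre is touched.

Step 7
Reactants: 11 C2 ketone
Product: 13 9α-(but-3-ynyl)-4,4,8,10β-tetramethyl-5α-decalin-7-ene-6β,9β-diol, via tosylhydrazone 12 (not isolated)
Conditions: p-toluenesulfonyl hydrazide, EtOH, 50 °C; evaporation; catecholborane (4 equiv), CHCl3, 0 °C; NaOAc·3H2O, 60 °C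
Reagents that add atoms: none
Why: Caglioti-type deoxygenation in its catecholborane variant: the C2 ketone condenses with the sulfonyl hydrazide, hydride is delivered to C=N, and the diazene formed loses sulfinate and N2 to leave CH2, under conditions that should spare the terminal alkyne, the C7=C8 bond and the tertiary allylic alcohol.

Step 8
Reactants: 13 alkyne diol
Product: 15 ethyl (13E)-6β,9β-dihydroxylabda-7,13-dien-15-oate (side chain on the α face of C9), via alkenylalane 14 (not isolated)
Conditions: AlMe3 (5 equiv), Cp2ZrCl2 (zirconocene dichloride, 0.3 equiv), CH2Cl2, 0 → 23 °C; ClCO2Et, 0 → 23 °C; aqueous potassium sodium tartrate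
Reagents that add atoms: trimethylaluminium, C[Al](C)C; ethyl chloroformate, CCOC(=O)Cl
Why: Negishi zirconium-catalysed carboalumination should add CH3 (to C13) and Al (to C14) syn across the terminal alkyne, and acylation of the alkenyl–Al bond by the chloroformate proceeds with retention, which fixes the 13E geometry; the two hydroxyl groups are carried as aluminium alkoxides.

Step 9
Reactants: 15 ethyl ester
Product: 16 (13E)-6β,9β-dihydroxylabda-7,13-dien-15-oic acid (side chain on the α face of C9)
Conditions: LiOH·H2O, THF/MeOH/H2O, 40 °C; 0.5 M HCl to pH 4, 0 °C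
Reagents that add atoms: lithium hydroxide, [Li+].[OH-]
Why: Saponification is placed here because no other ester is present yet, and the mild cold acidification should avoid ionisation of the tertiary allylic alcohol.

Step 10
Reactants: 16 dihydroxy acid
Product: 18 (13E)-6β-acetoxy-9β-hydroxylabda-7,13-dien-15-oic acid, via mixed anhydride 17 (not isolated)
Conditions: Ac2O (4 equiv), 4-(dimethylamino)pyridine (0.2 equiv), pyridine, 40 °C; then THF/H2O, 23 °C
Reagents that add atoms: acetic anhydride, CC(=O)OC(C)=O
Why: Nucleophile-catalysed acylation should acetylate the secondary 6β-hydroxyl while the tertiary C9 hydroxyl is too hindered to react; the mixed anhydride formed at C15 is hydrolysed in the aqueous stage, and C6 keeps its configuration because its C–O bond is not broken.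

Step 11
Reactants: 18 6β-acetoxy tertiary allylic alcohol
Product: 20 (13E)-6β-acetoxy-7α-(3-methylbutanoyloxy)labda-8,13-dien-15-oic acid, via acetoxonium ion 19 (not isolated)
Conditions: 3-methylbutanoic acid/CH2Cl2 (1:1), p-toluenesulfonic acid (0.1 equiv), 4 Å molecular sieves, 0 → 23 °C
Reagents that add atoms: 3-methylbutanoic acid, CC(C)CC(=O)O
Why: Acid-mediated allylic transposition of a tertiary allylic alcohol with neighbouring-group participation: ionisation at C9 should give the C7–C8–C9 allyl cation, the axial 6β-acetate captures it at C7 on the β face as the cis-fused acetoxonium ion, and 3-methylbutanoic acid opens this ion at the allylic C7 with inversion from the unhindered α face, giving the 7α-ester trans to the 6β-acetate and the tetrasubstituted C8=C9 bond.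

## Compound list

1 | mesityl oxide (4-methylpent-3-en-2-one) | CC(=O)C=C(C)C | starting material
2 | lithium 4-methylpenta-1,3-dien-2-olate | [Li+].[O-]C(=C)C=C(C)C | intermediate
3 | 4-methyl-2-(triisopropylsilyloxy)penta-1,3-diene | C=C(O[Si](C(C)C)(C(C)C)C(C)C)C=C(C)C | intermediate
4 | 2,6-dimethyl-1,4-benzoquinone | CC1=CC(=O)C=C(C)C1=O | starting material
5 | cis-fused cycloadduct, (4aR,8aS)-2,5,5,8a-tetramethyl-7-(triisopropylsilyloxy)-4a,5,8,8a-tetrahydronaphthalene-1,4-dione | O=C1C=C(C)C(=O)[C@@]2(C)CC(O[Si](C(C)C)(C(C)C)C(C)C)=CC(C)(C)[C@@H]12 | intermediate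
6 | trans-fused enedione, (4aS,8aS)-isomer of 5 | O=C1C=C(C)C(=O)[C@@]2(C)CC(O[Si](C(C)C)(C(C)C)C(C)C)=CC(C)(C)[C@H]12 | intermediate
7 | 6β-hydroxy-4,4,8,10β-tetramethyl-2-(triisopropylsilyloxy)-5α-decalin-2,7-dien-9-one | O[C@@H]1C=C(C)C(=O)[C@@]2(C)CC(O[Si](C(C)C)(C(C)C)C(C)C)=CC(C)(C)[C@H]12 | intermediate
8 | 4-bromo-1-(trimethylsilyl)but-1-yne | C[Si](C)(C)C#CCCBr | starting material
9 | [4-(trimethylsilyl)but-3-ynyl]magnesium bromide | C[Si](C)(C)C#CCC[Mg]Br | intermediate
10 | 6β,9β-dihydroxy-9α-[4-(trimethylsilyl)but-3-ynyl]-4,4,8,10β-tetramethyl-2-(triisopropylsilyloxy)-5α-decalin-2,7-diene | O[C@@H]1C=C(C)[C@@](O)(CCC#C[Si](C)(C)C)[C@@]2(C)CC(O[Si](C(C)C)(C(C)C)C(C)C)=CC(C)(C)[C@H]12 | intermediate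
11 | 9α-(but-3-ynyl)-6β,9β-dihydroxy-4,4,8,10β-tetramethyl-5α-decalin-7-en-2-one | O[C@@H]1C=C(C)[C@@](O)(CCC#C)[C@@]2(C)CC(=O)CC(C)(C)[C@H]12 | intermediate
12 | C2 p-toluenesulfonylhydrazone of 11 | O[C@@H]1C=C(C)[C@@](O)(CCC#C)[C@@]2(C)CC(=NNS(=O)(=O)c3ccc(C)cc3)CC(C)(C)[C@H]12 | intermediate
13 | 9α-(but-3-ynyl)-4,4,8,10β-tetramethyl-5α-decalin-7-ene-6β,9β-diol | O[C@@H]1C=C(C)[C@@](O)(CCC#C)[C@@]2(C)CCCC(C)(C)[C@H]12 | intermediate
14 | (E)-alkenyldimethylalane of 13 with both hydroxyls as dimethylaluminium alkoxides | C[Al](C)O[C@@H]1C=C(C)[C@@](O[Al](C)C)(CC/C(C)=C/[Al](C)C)[C@@]2(C)CCCC(C)(C)[C@H]12 | intermediate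
15 | ethyl (13E)-6β,9β-dihydroxylabda-7,13-dien-15-oate (side chain α at C9) | O[C@@H]1C=C(C)[C@@](O)(CC/C(C)=C/C(=O)OCC)[C@@]2(C)CCCC(C)(C)[C@H]12 | intermediate
16 | (13E)-6β,9β-dihydroxylabda-7,13-dien-15-oic acid (side chain α at C9) | O[C@@H]1C=C(C)[C@@](O)(CC/C(C)=C/C(=O)O)[C@@]2(C)CCCC(C)(C)[C@H]12 | intermediate
17 | mixed acetic anhydride of 18 at C15 | CC(=O)O[C@@H]1C=C(C)[C@@](O)(CC/C(C)=C/C(=O)OC(C)=O)[C@@]2(C)CCCC(C)(C)[C@H]12 | intermediate
18 | (13E)-6β-acetoxy-9β-hydroxylabda-7,13-dien-15-oic acid (side chain α at C9) | CC(=O)O[C@@H]1C=C(C)[C@@](O)(CC/C(C)=C/C(=O)O)[C@@]2(C)CCCC(C)(C)[C@H]12 | intermediate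
19 | 6β,7β-acetoxonium (2-methyl-1,3-dioxolan-2-ylium) ion with C8=C9, as its p-toluenesulfonate | O3[C@@H]1[C@H]([O+]=C3C)C(C)=C(CC/C(C)=C/C(=O)O)[C@@]2(C)CCCC(C)(C)[C@H]12.Cc1ccc(cc1)S(=O)(=O)[O-] | intermediate
20 | (13E)-6β-acetoxy-7α-(3-methylbutanoyloxy)labda-8,13-dien-15-oic acid | CC(=O)O[C@@H]1[C@@H](OC(=O)CC(C)C)C(C)=C(CC/C(C)=C/C(=O)O)[C@@]2(C)CCCC(C)(C)[C@H]12 | target

## Step count and risks

Total step count: 11. Longest linear sequence: 11 steps (1 → 20); quinone 4 and bromide 8 are commercial.

Steps most likely to fail:

Step 2. The process at risk is loss of enantiofacial control: the hindered gem-dimethyl terminus slows the catalyst-bound pathway, so an unselective background or proton-catalysed Mukaiyama–Michael addition may compete. The fallback replaces catalytic stereocontrol by separation. It sets out from 3 and 4, which are combined with the achiral Lewis acid BF3·OEt2 (CH2Cl2, −78 °C); this binds the same C6 carbonyl and should give the racemic cis adduct, that is 5 together with its antipode ent-5 F1. Epimerisation as in step 3 should give 6 together with its antipode ent-6 F2. The pair is resolved by preparative chromatography on a cellulose tris(3,5-dimethylphenylcarbamate) phase, and the route is rejoined at 6.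

Step 11. The process at risk is diversion of the allyl cation: proton loss to dienes, capture on the β face, or acyl scrambling through an orthoester if water is not excluded. The fallback replaces the cationic substitution by oxidation, reduction and inversion. It sets out from 18. Babler–Dauben oxidative transposition with pyridinium chlorochromate, [C5H5NH][CrO3Cl], in CH2Cl2 should give (13E)-6β-acetoxy-7-oxolabda-8,13-dien-15-oic acid F4. Luche reduction (NaBH4, CeCl3·7H2O, MeOH, −40 °C), with hydride from the α face, should give (13E)-6β-acetoxy-7β-hydroxylabda-8,13-dien-15-oic acid F5. Mitsunobu inversion (PPh3, diisopropyl azodicarboxylate, excess 3-methylbutanoic acid, toluene, 0 °C) should then install the 7α-ester and rejoin the route at 20.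

Step 3. The process at risk is an incomplete or unfavourable equilibration, since the cis- and trans-fused enediones may lie close in energy because of the syn-axial C4 and C10 methyl groups. The fallback replaces thermodynamic by kinetic control. It sets out from 5, which is deprotonated at C5 with KN(SiMe3)2 (THF, −78 °C) to the potassium dienolate F3. Rapid quenching with acetic acid at −78 °C should protonate C5 axially on the α face, anti to the C10 methyl group, and rejoin the route at 6.

Further compounds
F1 | step 2 | ent-5, antipode of the cis-fused cycloadduct | O=C1C=C(C)C(=O)[C@]2(C)CC(O[Si](C(C)C)(C(C)C)C(C)C)=CC(C)(C)[C@H]12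
F2 | step 2 | ent-6, antipode of the trans-fused enedione | O=C1C=C(C)C(=O)[C@]2(C)CC(O[Si](C(C)C)(C(C)C)C(C)C)=CC(C)(C)[C@@H]12
F3 | step 3 | potassium C5–C6 dienolate of 5 | [K+].[O-]C1C=C(C)C(=O)[C@@]2(C)CC(O[Si](C(C)C)(C(C)C)C(C)C)=CC(C)(C)C=12
F4 | step 11 | (13E)-6β-acetoxy-7-oxolabda-8,13-dien-15-oic acid | CC(=O)O[C@@H]1C(=O)C(C)=C(CC/C(C)=C/C(=O)O)[C@@]2(C)CCCC(C)(C)[C@H]12
F5 | step 11 | (13E)-6β-acetoxy-7β-hydroxylabda-8,13-dien-15-oic acid | CC(=O)O[C@@H]1[C@H](O)C(C)=C(CC/C(C)=C/C(=O)O)[C@@]2(C)CCCC(C)(C)[C@H]12
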